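## Retrosynthetic overview

1. The target comes from a 9‑hydroxy‑2‑silyloxy germacranolide by C9 acetylation, desilylation and oxidation of the C2 carbinol.
2. Key step: an open‑chain α‑hydroxy aldehyde carrying a Morita–Baylis–Hillman acetate undergoes Pd(PPh3)4/InI umpolung allylation with lactonisation. The C7–C8 bond, the ten‑membered carbocycle and the α‑methylene‑γ‑lactone form in one operation, setting C7 and C8.
3. The open chain comes from an indium Barbier allylation (C2–C3) of an East epoxy aldehyde with a West allyl bromide.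
4. West (C3–C7, C11–C13): Sonogashira coupling, Z‑reduction, Sharpless epoxidation, Morita–Baylis–Hillman reaction, then Ti‑mediated epoxide opening by (R)‑2‑methylbutanoic acid (C5, C6).
5. East (C8–C2): (S)‑glycerate → butenolide → Z‑triol → hydroxyl‑directed epoxidation (C1, C10). Ring order: oxirane first, then carbocycle and lactone together.

Assumption: atoms are numbered as a germacran‑12,8‑olide (ring C1–C10, lactone carbons C11–C13, C14 methyl on C10, C15 methylene on C4), and (R)‑2‑methylbutanoic acid, D‑(−)‑diethyl tartrate and methyl (S)‑2,2‑dimethyl‑1,3‑dioxolane‑4‑carboxylate are bought as single enantiomers.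

## Route

Step 1
Reactants: 1 methyl (S)‑2,2‑dimethyl‑1,3‑dioxolane‑4‑carboxylate
Product: 3 (S)‑1‑(2,2‑dimethyl‑1,3‑dioxolan‑4‑yl)ethan‑1‑one, via Weinreb amide 2 (not isolated)
Conditions: MeNHOMe·HCl, iPrMgCl, THF, −20 °C; then MeMgBr, −20 → 0 °C
Reagents that add atoms: methylmagnesium bromide, C[Mg]Br
Why: Weinreb ketone synthesis, in which the amide formed in the flask gives a chelated adduct with MeMgBr that stops at the methyl ketone and leaves the C9 stereocentre untouched.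

Step 2
Reactants: 3 (S)‑1‑(2,2‑dimethyl‑1,3‑dioxolan‑4‑yl)ethan‑1‑one
Product: 5 (R)‑5‑(hydroxymethyl)‑4‑methylfuran‑2(5H)‑one, via Z‑enoate 4 (not isolated)
Conditions: Ph3P=CHCO2Me, MeOH, 0 °C → rt; then 1 M aq. HCl, rt
Reagents that add atoms: methyl (triphenylphosphoranylidene)acetate, COC(=O)C=P(c1ccccc1)(c1ccccc1)c1ccccc1
Why: Wittig olefination of the α‑alkoxy methyl ketone in methanol gives mainly the Z enoate, and after acetonide cleavage only that isomer lactonises, so the butenolide locks the C1=C10 Z geometry while C9 keeps the glycerate configuration.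

Step 3
Reactants: 5 (R)‑5‑(hydroxymethyl)‑4‑methylfuran‑2(5H)‑one
Product: 6 (2Z,4R)‑3‑methylpent‑2‑ene‑1,4,5‑triol
Conditions: iBu2AlH (3.5 equiv), CH2Cl2, −78 → 0 °C
Reagents that add atoms: none
Why: Hydride reduction of the butenolide (lactone to lactol to ring‑opened allylic alcohol, 1,2‑delivery) gives the Z‑ene‑1,4‑diol without changing the alkene geometry or C9.

Step 4
Reactants: 6 (2Z,4R)‑3‑methylpent‑2‑ene‑1,4,5‑triol
Product: 7 (1S)‑1‑[(2R,3S)‑3‑(hydroxymethyl)‑2‑methyloxiran‑2‑yl]ethane‑1,2‑diol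
Conditions: mCPBA, NaHCO3, CH2Cl2, 0 °C
Reagents that add atoms: 3‑chloroperoxybenzoic acid, OOC(=O)c1cccc(Cl)c1
Why: Hydroxyl‑directed Prilezhaev epoxidation, in which the C9 hydrogen eclipses the Z alkene to minimise allylic 1,3‑strain and the hydrogen‑bonded peracid delivers oxygen to the face of the C9 hydroxyl, gives the threo epoxy alcohol and sets C10 and C1.

Step 5
Reactants: 7 (1S)‑1‑[(2R,3S)‑3‑(hydroxymethyl)‑2‑methyloxiran‑2‑yl]ethane‑1,2‑diol
Product: 8 [(2S,3S)‑3‑[(4S)‑2,2‑dimethyl‑1,3‑dioxolan‑4‑yl]‑3‑methyloxiran‑2‑yl]methanol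
Conditions: Me2C(OMe)2, PPTS (cat.), acetone, 0 °C
Reagents that add atoms: 2,2‑dimethoxypropane, COC(C)(C)OC
Why: Acid‑catalysed transketalisation protects the terminal 1,2‑diol as the five‑membered acetonide and leaves the C2 hydroxyl free.

Step 6
Reactants: 8 [(2S,3S)‑3‑[(4S)‑2,2‑dimethyl‑1,3‑dioxolan‑4‑yl]‑3‑methyloxiran‑2‑yl]methanol
Product: 9 (2R,3R)‑3‑[(4S)‑2,2‑dimethyl‑1,3‑dioxolan‑4‑yl]‑3‑methyloxirane‑2‑carbaldehyde
Conditions: Dess–Martin periodinane, NaHCO3, CH2Cl2, 0 °C → rt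
Reagents that add atoms: none
Why: Dess–Martin oxidation under buffered neutral conditions gives the α,β‑epoxy aldehyde without epoxide opening or epimerisation.

Step 7
Reactants: 10 (2‑bromoprop‑2‑en‑1‑yl)trimethylsilane; 11 prop‑2‑yn‑1‑ol
Product: 12 4‑methylidene‑5‑(trimethylsilyl)pent‑2‑yn‑1‑ol
Conditions: Pd(PPh3)2Cl2 (3 mol %), CuI (6 mol %), Et3N, THF, rt
Reagents that add atoms: none
Why: Sonogashira coupling of the 2‑bromoalkene with the terminal alkyne forms the C4–C5 bond and leaves the allylsilane intact.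

Step 8
Reactants: 12 4‑methylidene‑5‑(trimethylsilyl)pent‑2‑yn‑1‑ol
Product: 13 (2Z)‑4‑methylidene‑5‑(trimethylsilyl)pent‑2‑en‑1‑ol
Conditions: Zn dust, Cu(OAc)2, AgNO3, MeOH/H2O (1:1), rt
Reagents that add atoms: none
Why: Activated‑zinc (Boland‑type) semi‑reduction of the conjugated enyne is cis‑selective and stops at the Z diene.

Step 9
Reactants: 13 (2Z)‑4‑methylidene‑5‑(trimethylsilyl)pent‑2‑en‑1‑ol
Product: 14 [(2R,3S)‑3‑[3‑(trimethylsilyl)prop‑1‑en‑2‑yl]oxiran‑2‑yl]methanol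
Conditions: Ti(OiPr)4 (20 mol %), D‑(−)‑diethyl tartrate (24 mol %), tBuOOH, 4 Å MS, CH2Cl2, −20 °C
Reagents that add atoms: tert‑butyl hydroperoxide, CC(C)(C)OO
Why: Sharpless asymmetric epoxidation with the D‑tartrate epoxidises only the allylic‑alcohol alkene and gives the (2R,3S) cis‑epoxy alcohol under reagent control, which sets C6 and the C5 centre that is inverted in step 12.

Step 10
Reactants: 14 [(2R,3S)‑3‑[3‑(trimethylsilyl)prop‑1‑en‑2‑yl]oxiran‑2‑yl]methanol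
Product: 15 (2S,3S)‑3‑[3‑(trimethylsilyl)prop‑1‑en‑2‑yl]oxirane‑2‑carbaldehyde
Conditions: Dess–Martin periodinane, NaHCO3, CH2Cl2, 0 °C
Reagents that add atoms: none
Why: Dess–Martin oxidation gives the cis‑epoxy aldehyde under neutral conditions that spare the vinyl epoxide and the allylsilane.

Step 11
Reactants: 15 (2S,3S)‑3‑[3‑(trimethylsilyl)prop‑1‑en‑2‑yl]oxirane‑2‑carbaldehyde
Product: 16 methyl 2‑[hydroxy{(2R,3S)‑3‑[3‑(trimethylsilyl)prop‑1‑en‑2‑yl]oxiran‑2‑yl}methyl]prop‑2‑enoate (both C7 epimers)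
Conditions: methyl acrylate (5 equiv), DABCO (0.5 equiv), rt
Reagents that add atoms: methyl acrylate, C=CC(=O)OC
Why: Morita–Baylis–Hillman reaction of the activated epoxy aldehyde installs C11–C13, and the C7 carbinol mixture is harmless because C7 becomes trigonal in step 19.

Step 12
Reactants: 16 methyl 2‑[hydroxy{(2R,3S)‑3‑[3‑(trimethylsilyl)prop‑1‑en‑2‑yl]oxiran‑2‑yl}methyl]prop‑2‑enoate; 17 (R)‑2‑methylbutanoic acid
Product: 18 methyl (4R,5R)‑3,4‑dihydroxy‑2,6‑dimethylidene‑5‑{[(2R)‑2‑methylbutanoyl]oxy}‑7‑(trimethylsilyl)heptanoate (C3 epimers; heptanoate C3, C4, C5 are target C7, C6, C5)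
Conditions: Ti(OiPr)4 (1.5 equiv), CH2Cl2, rt
Reagents that add atoms: none
Why: Titanium‑assisted regioselective opening of the 2,3‑epoxy alcohol, in which the Ti‑bound carboxylate attacks the distal allylic carbon C5 by SN2 with inversion, gives the 5,6‑threo pattern with the ester on C5 and free hydroxyls on C6 and C7.

Step 13
Reactants: 18 methyl (4R,5R)‑3,4‑dihydroxy‑2,6‑dimethylidene‑5‑{[(2R)‑2‑methylbutanoyl]oxy}‑7‑(trimethylsilyl)heptanoate
Product: 19 methyl (4R,5R)‑3,4‑bis(acetyloxy)‑2,6‑dimethylidene‑5‑{[(2R)‑2‑methylbutanoyl]oxy}‑7‑(trimethylsilyl)heptanoate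
Conditions: Ac2O, pyridine, DMAP (cat.), CH2Cl2, 0 °C
Reagents that add atoms: acetic anhydride, CC(=O)OC(C)=O
Why: DMAP‑catalysed acetylation gives the final C6 acetate and the allylic Morita–Baylis–Hillman acetate that is the leaving group in step 19.

Step 14
Reactants: 19 methyl (4R,5R)‑3,4‑bis(acetyloxy)‑2,6‑dimethylidene‑5‑{[(2R)‑2‑methylbutanoyl]oxy}‑7‑(trimethylsilyl)heptanoate
Product: 20 methyl (4R,5R)‑3,4‑bis(acetyloxy)‑6‑(bromomethyl)‑2‑methylidene‑5‑{[(2R)‑2‑methylbutanoyl]oxy}hept‑6‑enoate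
Conditions: NBS, propylene oxide, CH2Cl2, −78 °C
Reagents that add atoms: N‑bromosuccinimide, O=C1CCC(=O)N1Br
Why: Electrophilic bromodesilylation (SE2′) of the allylsilane gives the 2‑substituted allyl bromide, while the electron‑poor acrylate does not react.

Step 15
Reactants: 20 methyl (4R,5R)‑3,4‑bis(acetyloxy)‑6‑(bromomethyl)‑2‑methylidene‑5‑{[(2R)‑2‑methylbutanoyl]oxy}hept‑6‑enoate; 9 (2R,3R)‑3‑[(4S)‑2,2‑dimethyl‑1,3‑dioxolan‑4‑yl]‑3‑methyloxirane‑2‑carbaldehyde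
Product: 21 open‑chain C2 alcohol (C6,C7‑diacetate; C5 ester; C1–C10 epoxide; O8,O9‑acetonide; C2 and C7 epimers)
Conditions: In powder, THF/H2O (3:1), rt
Reagents that add atoms: none
Why: Indium‑mediated Barbier allylation joins the fragments at C2–C3 under neutral aqueous conditions that spare the epoxide, the esters and the allylic acetate, and the C2 epimers converge on oxidation in step 22.

Step 16
Reactants: 21 open‑chain C2 alcohol
Product: 22 C2 tert‑butyldimethylsilyl ether of 21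
Conditions: TBSOTf, 2,6‑lutidine, CH2Cl2, −78 °C
Reagents that add atoms: tert‑butyldimethylsilyl trifluoromethanesulfonate, CC(C)(C)[Si](C)(C)OS(=O)(=O)C(F)(F)F
Why: Silylation with the silyl triflate masks the C2 oxygen, so that no C2 ketone can compete with the aldehyde in step 19 and C2 is not acetylated in step 20.

Step 17
Reactants: 22 C2 tert‑butyldimethylsilyl ether of 21
Product: 23 C8,C9‑diol
Conditions: PPTS (0.2 equiv), MeOH, rt
Reagents that add atoms: none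
Why: Acid‑catalysed acetal exchange with methanol removes the terminal acetonide, while the secondary silyl ether, the epoxide and the esters survive the mild pyridinium acid.

Step 18
Reactants: 23 C8,C9‑diol
Product: 24 α‑hydroxy aldehyde (C8 aldehyde, free C9 hydroxyl)
Conditions: TEMPO (10 mol %), N‑chlorosuccinimide, Bu4NCl, CH2Cl2/aq. NaHCO3–K2CO3 (pH 8.6), 0 °C
Reagents that add atoms: none
Why: Oxoammonium (TEMPO) oxidation takes the primary C8 hydroxyl in preference to the hindered secondary C9 hydroxyl and causes no glycol cleavage; the aldehyde is used crude.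

Step 19
Reactants: 24 α‑hydroxy aldehyde (C8 aldehyde, free C9 hydroxyl)
Product: 27 9‑hydroxy‑2‑silyloxy germacran‑12,8‑olide, via allylindium 25 (not isolated), via hydroxy ester 26 (not isolated)
Conditions: Pd(PPh3)4 (10 mol %), InI (2 equiv), THF/H2O (20:1), 2 mM, rt; then PPTS (cat.), rt
Reagents that add atoms: none
Why: Proposed new method: zerovalent palladium ionises the Morita–Baylis–Hillman acetate to a 2‑(methoxycarbonyl)allyl complex that InI reduces to the Z allylindium 25, which adds through C7 to the indium‑chelated α‑hydroxy aldehyde in a chair transition state (7,8‑syn from the Z allyl geometry, 8,9‑syn from chelation by the C9 hydroxyl) to close the ten‑membered ring, and the C8 alkoxide then acylates on the methyl ester to give the cis‑fused α‑methylene lactone; the closest known reactions are the intermolecular palladium/InI umpolung carbonyl allylation of allylic acetates and the Barbier or Nozaki–Hiyama lactone annulation of 2‑(alkoxycarbonyl)allyl halides.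

Step 20
Reactants: 27 9‑hydroxy‑2‑silyloxy germacran‑12,8‑olide
Product: 28 6,9‑diacetate with C2 silyl ether
Conditions: Ac2O, DMAP, pyridine, CH2Cl2, rt
Reagents that add atoms: acetic anhydride, CC(=O)OC(C)=O
Why: DMAP‑catalysed acetylation esterifies the only free hydroxyl (C9) without touching its configuration.

Step 21
Reactants: 28 6,9‑diacetate with C2 silyl ether
Product: 29 C2 alcohol (C2 epimers)
Conditions: HF·pyridine, pyridine, THF, 0 °C → rt
Reagents that add atoms: none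
Why: Buffered fluoride desilylation frees the C2 hydroxyl without opening the epoxide or adding to the α‑methylene lactone.

Step 22
Reactants: 29 C2 alcohol (C2 epimers)
Product: 30 (1R,5R,6R,7R,8R,9S,10R)‑6,9‑bis(acetyloxy)‑1,10‑epoxy‑5‑{[(2R)‑2‑methylbutanoyl]oxy}‑2‑oxogermacra‑4(15),11(13)‑dien‑12,8‑olide
Conditions: Dess–Martin periodinane, NaHCO3, CH2Cl2, 0 °C → rt
Reagents that add atoms: none
Why: Dess–Martin oxidation converts both C2 epimers into the epoxy ketone under neutral conditions that do not move the C4 exocyclic alkene into conjugation.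

## Compound list

1 | methyl (S)‑2,2‑dimethyl‑1,3‑dioxolane‑4‑carboxylate | COC(=O)[C@@H]1COC(C)(C)O1 | starting material
2 | (S)‑N‑methoxy‑N,2,2‑trimethyl‑1,3‑dioxolane‑4‑carboxamide | CON(C)C(=O)[C@@H]1COC(C)(C)O1 | intermediate (not isolated)
3 | (S)‑1‑(2,2‑dimethyl‑1,3‑dioxolan‑4‑yl)ethan‑1‑one | CC(=O)[C@@H]1COC(C)(C)O1 | intermediate
4 | methyl (Z)‑3‑[(4R)‑2,2‑dimethyl‑1,3‑dioxolan‑4‑yl]but‑2‑enoate | COC(=O)/C=C(/C)[C@@H]1COC(C)(C)O1 | intermediate (not isolated)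
5 | (R)‑5‑(hydroxymethyl)‑4‑methylfuran‑2(5H)‑one | CC1=CC(=O)O[C@H]1CO | intermediate
6 | (2Z,4R)‑3‑methylpent‑2‑ene‑1,4,5‑triol | OC/C=C(/C)[C@@H](O)CO | intermediate
7 | (1S)‑1‑[(2R,3S)‑3‑(hydroxymethyl)‑2‑methyloxiran‑2‑yl]ethane‑1,2‑diol | OC[C@@H]1O[C@]1(C)[C@@H](O)CO | intermediate
8 | [(2S,3S)‑3‑[(4S)‑2,2‑dimethyl‑1,3‑dioxolan‑4‑yl]‑3‑methyloxiran‑2‑yl]methanol | OC[C@@H]1O[C@]1(C)[C@@H]1COC(C)(C)O1 | intermediate
9 | (2R,3R)‑3‑[(4S)‑2,2‑dimethyl‑1,3‑dioxolan‑4‑yl]‑3‑methyloxirane‑2‑carbaldehyde | O=C[C@@H]1O[C@]1(C)[C@@H]1COC(C)(C)O1 | intermediate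
10 | (2‑bromoprop‑2‑en‑1‑yl)trimethylsilane | C=C(Br)C[Si](C)(C)C | starting material
11 | prop‑2‑yn‑1‑ol | OCC#C | starting material
12 | 4‑methylidene‑5‑(trimethylsilyl)pent‑2‑yn‑1‑ol | OCC#CC(=C)C[Si](C)(C)C | intermediate
13 | (2Z)‑4‑methylidene‑5‑(trimethylsilyl)pent‑2‑en‑1‑ol | OC/C=C\C(=C)C[Si](C)(C)C | intermediate
14 | [(2R,3S)‑3‑[3‑(trimethylsilyl)prop‑1‑en‑2‑yl]oxiran‑2‑yl]methanol | OC[C@H]1O[C@H]1C(=C)C[Si](C)(C)C | intermediate
15 | (2S,3S)‑3‑[3‑(trimethylsilyl)prop‑1‑en‑2‑yl]oxirane‑2‑carbaldehyde | O=C[C@H]1O[C@H]1C(=C)C[Si](C)(C)C | intermediate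
16 | methyl 2‑[hydroxy{(2R,3S)‑3‑[3‑(trimethylsilyl)prop‑1‑en‑2‑yl]oxiran‑2‑yl}methyl]prop‑2‑enoate (C7 epimers) | C=C(C(=O)OC)C(O)[C@H]1O[C@H]1C(=C)C[Si](C)(C)C | intermediate
17 | (R)‑2‑methylbutanoic acid | CC[C@@H](C)C(=O)O | starting material
18 | methyl (4R,5R)‑3,4‑dihydroxy‑2,6‑dimethylidene‑5‑{[(2R)‑2‑methylbutanoyl]oxy}‑7‑(trimethylsilyl)heptanoate (C3 epimers) | C=C(C(=O)OC)C(O)[C@@H](O)[C@H](OC(=O)[C@H](C)CC)C(=C)C[Si](C)(C)C | intermediate
19 | methyl (4R,5R)‑3,4‑bis(acetyloxy)‑2,6‑dimethylidene‑5‑{[(2R)‑2‑methylbutanoyl]oxy}‑7‑(trimethylsilyl)heptanoate (C3 epimers) | C=C(C(=O)OC)C(OC(C)=O)[C@@H](OC(C)=O)[C@H](OC(=O)[C@H](C)CC)C(=C)C[Si](C)(C)C | intermediate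
20 | methyl (4R,5R)‑3,4‑bis(acetyloxy)‑6‑(bromomethyl)‑2‑methylidene‑5‑{[(2R)‑2‑methylbutanoyl]oxy}hept‑6‑enoate (C3 epimers) | C=C(C(=O)OC)C(OC(C)=O)[C@@H](OC(C)=O)[C@H](OC(=O)[C@H](C)CC)C(=C)CBr | intermediate
21 | open‑chain C2 alcohol: C13=C11(CO2Me)–C7H(OAc)–C6H(OAc)–C5H(O‑acyl)–C4(=CH2)–C3H2–C2H(OH)–C1/C10 epoxide–C9,C8 acetonide; C2 and C7 epimers, other centres as in 30 | C=C(C(=O)OC)C(OC(C)=O)[C@@H](OC(C)=O)[C@H](OC(=O)[C@H](C)CC)C(=C)CC(O)[C@@H]1O[C@]1(C)[C@@H]1COC(C)(C)O1 | intermediate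
22 | C2 tert‑butyldimethylsilyl ether of 21 | C=C(C(=O)OC)C(OC(C)=O)[C@@H](OC(C)=O)[C@H](OC(=O)[C@H](C)CC)C(=C)CC(O[Si](C)(C)C(C)(C)C)[C@@H]1O[C@]1(C)[C@@H]1COC(C)(C)O1 | intermediate
23 | C8,C9‑diol from 22 (acetonide removed) | C=C(C(=O)OC)C(OC(C)=O)[C@@H](OC(C)=O)[C@H](OC(=O)[C@H](C)CC)C(=C)CC(O[Si](C)(C)C(C)(C)C)[C@@H]1O[C@]1(C)[C@@H](O)CO | intermediate
24 | α‑hydroxy aldehyde (C8 aldehyde, C9 hydroxyl, C2 silyl ether) | C=C(C(=O)OC)C(OC(C)=O)[C@@H](OC(C)=O)[C@H](OC(=O)[C@H](C)CC)C(=C)CC(O[Si](C)(C)C(C)(C)C)[C@@H]1O[C@]1(C)[C@@H](O)C=O | intermediate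
25 | (Z)‑allylindium acetate iodide (indium on C13, C11=C7 alkene, C6 cis to CH2In) | COC(=O)/C(C[In](I)OC(C)=O)=C/[C@@H](OC(C)=O)[C@H](OC(=O)[C@H](C)CC)C(=C)CC(O[Si](C)(C)C(C)(C)C)[C@@H]1O[C@]1(C)[C@@H](O)C=O | intermediate (not isolated)
26 | ten‑membered 8,9‑dihydroxy methyl ester (ring closed at C7–C8, lactone not yet formed) | C=C(C(=O)OC)[C@@H]1[C@@H](OC(C)=O)[C@H](OC(=O)[C@H](C)CC)C(=C)CC(O[Si](C)(C)C(C)(C)C)[C@@H]2O[C@]2(C)[C@@H](O)[C@@H]1O | intermediate (not isolated)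
27 | 9‑hydroxy‑2‑(tert‑butyldimethylsilyloxy) analogue of 30 (6‑acetate, 5‑ester, 1,10‑epoxide, 12,8‑olide; C2 epimers) | C=C1C(=O)O[C@@H]2[C@H]1[C@@H](OC(C)=O)[C@H](OC(=O)[C@H](C)CC)C(=C)CC(O[Si](C)(C)C(C)(C)C)[C@@H]1O[C@]1(C)[C@H]2O | intermediate
28 | 6,9‑diacetate with C2 silyl ether | C=C1C(=O)O[C@@H]2[C@H]1[C@@H](OC(C)=O)[C@H](OC(=O)[C@H](C)CC)C(=C)CC(O[Si](C)(C)C(C)(C)C)[C@@H]1O[C@]1(C)[C@H]2OC(C)=O | intermediate
29 | 2‑hydroxy precursor of 30 (C2 epimers) | C=C1C(=O)O[C@@H]2[C@H]1[C@@H](OC(C)=O)[C@H](OC(=O)[C@H](C)CC)C(=C)CC(O)[C@@H]1O[C@]1(C)[C@H]2OC(C)=O | intermediate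
30 | (1R,5R,6R,7R,8R,9S,10R)‑6,9‑bis(acetyloxy)‑1,10‑epoxy‑5‑{[(2R)‑2‑methylbutanoyl]oxy}‑2‑oxogermacra‑4(15),11(13)‑dien‑12,8‑olide | C=C1C(=O)O[C@@H]2[C@H]1[C@@H](OC(C)=O)[C@H](OC(=O)[C@H](C)CC)C(=C)CC(=O)[C@@H]1O[C@]1(C)[C@H]2OC(C)=O | target

## Step count and risks

Total step count: 22. Longest linear sequence: 16 steps (steps 7–22, from 10 and 11); the East branch contributes steps 1–6.

The three steps most likely to fail:

**Step 19.** The ring closure may fail or give the wrong C7/C8 diastereomer. Zerovalent palladium may also ionise the C5 allylic ester, the allylindium may eliminate the neighbouring C6 acetate, and trivalent indium may open the epoxide. Fallback: form the lactone intermolecularly and close the carbocycle last at C2–C3, where no stereocentre is at stake. It sets out from 8 and 19 and comes back at 29.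
- TBSCl/imidazole on 8 gives the primary silyl ether F1, PPTS/MeOH the diol F2, and TEMPO/N‑chlorosuccinimide the α‑hydroxy aldehyde F3.
- MgBr2·OEt2 converts 19 into the (Z)‑allylic bromide F4; a palladium‑free indium Barbier coupling of F4 with F3 in THF/H2O, then PPTS, gives the open‑chain α‑methylene lactone F5.
- Ac2O/DMAP gives the C9 acetate F6, NBS the allyl bromide F7, HF·pyridine the primary alcohol F8, and Dess–Martin oxidation the epoxy aldehyde F9.
- A Nozaki–Hiyama allylation with CrCl2 (THF, high dilution) closes the ten‑membered ring to 29, and step 22 follows.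

**Step 12.** SN2′ attack, acyl migration or poor delivery on the secondary epoxy alcohol may intervene. Fallback: open the epoxide one stage earlier, on the primary epoxy alcohol. It sets out from 14 and comes back at 18. Ti(OiPr)4 and 17 open 14 at C5 to give the ester diol F10, TEMPO/N‑chlorosuccinimide oxidises its primary hydroxyl to the α‑hydroxy aldehyde F11, and the Morita–Baylis–Hillman reaction with methyl acrylate/DABCO returns to 18.

**Step 11.** DABCO may open the vinyl epoxide, or the reaction may stall. Fallback: replace amine catalysis by a preformed acrylate α‑anion equivalent. It sets out from 15 and comes back at 16. Hydroalumination of methyl propiolate with iBu2AlH/HMPA in THF at 0 °C gives the vinylalane F12, which adds to 15 at −78 °C.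

Further compounds

F1 | step 19 | C2 tert‑butyldimethylsilyl ether of 8 | CC(C)(C)[Si](C)(C)OC[C@@H]1O[C@]1(C)[C@@H]1COC(C)(C)O1
F2 | step 19 | C8,C9‑diol from F1 | CC(C)(C)[Si](C)(C)OC[C@@H]1O[C@]1(C)[C@@H](O)CO
F3 | step 19 | α‑hydroxy aldehyde (C8 aldehyde, C9 hydroxyl, C2 silyl ether) | CC(C)(C)[Si](C)(C)OC[C@@H]1O[C@]1(C)[C@@H](O)C=O
F4 | step 19 | methyl (2Z,4R,5R)‑4‑(acetyloxy)‑2‑(bromomethyl)‑6‑methylidene‑5‑{[(2R)‑2‑methylbutanoyl]oxy}‑7‑(trimethylsilyl)hept‑2‑enoate | COC(=O)/C(CBr)=C/[C@@H](OC(C)=O)[C@H](OC(=O)[C@H](C)CC)C(=C)C[Si](C)(C)C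
F5 | step 19 | open‑chain α‑methylene‑γ‑lactone (C7–C8 bond and 12,8‑lactone formed; C9 hydroxyl; allylsilane at C3; C2 silyl ether) | C=C1C(=O)O[C@@H]([C@H](O)[C@@]2(C)O[C@H]2CO[Si](C)(C)C(C)(C)C)[C@H]1[C@@H](OC(C)=O)[C@H](OC(=O)[C@H](C)CC)C(=C)C[Si](C)(C)C
F6 | step 19 | C9 acetate of F5 | C=C1C(=O)O[C@@H]([C@H](OC(C)=O)[C@@]2(C)O[C@H]2CO[Si](C)(C)C(C)(C)C)[C@H]1[C@@H](OC(C)=O)[C@H](OC(=O)[C@H](C)CC)C(=C)C[Si](C)(C)C
F7 | step 19 | C3 allyl bromide from F6 | C=C1C(=O)O[C@@H]([C@H](OC(C)=O)[C@@]2(C)O[C@H]2CO[Si](C)(C)C(C)(C)C)[C@H]1[C@@H](OC(C)=O)[C@H](OC(=O)[C@H](C)CC)C(=C)CBr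
F8 | step 19 | C2 primary alcohol from F7 | C=C1C(=O)O[C@@H]([C@H](OC(C)=O)[C@@]2(C)O[C@H]2CO)[C@H]1[C@@H](OC(C)=O)[C@H](OC(=O)[C@H](C)CC)C(=C)CBr
F9 | step 19 | C2 epoxy aldehyde from F8 | C=C1C(=O)O[C@@H]([C@H](OC(C)=O)[C@@]2(C)O[C@H]2C=O)[C@H]1[C@@H](OC(C)=O)[C@H](OC(=O)[C@H](C)CC)C(=C)CBr
F10 | step 12 | (2R,3R)‑1,2‑dihydroxy‑4‑methylidene‑5‑(trimethylsilyl)pentan‑3‑yl (2R)‑2‑methylbutanoate | OC[C@@H](O)[C@H](OC(=O)[C@H](C)CC)C(=C)C[Si](C)(C)C
F11 | step 12 | α‑hydroxy aldehyde from F10 (C7 aldehyde, C6 hydroxyl, C5 ester) | O=C[C@@H](O)[C@H](OC(=O)[C@H](C)CC)C(=C)C[Si](C)(C)C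
F12 | step 11 | [1‑(methoxycarbonyl)ethenyl]bis(2‑methylpropyl)aluminium | C=C(C(=O)OC)[Al](CC(C)C)CC(C)C
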